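**Retrosynthetic overview**
1. Structural feature: in the cycloheptene ring the run C10(O)–C8(Me)–C7–C6–C5–C1, with C4 attached to C5, matches the ring of (R)-carvone atom for atom (C1′=O, C2′–Me, C3′, C4′, C5′ with the isopropenyl carbon, C6′). Only C9 is missing between C10 and C8, and C5′ already has the configuration of C5.
2. Key disconnection: remove C9 (cut C8–C9 and C9–C10, restore C8–C10). 9-Bromo-dauc-8-en-10-one ⇒ silyloxy-dibromocyclopropane ⇒ C8=C10 silyl enol ether of a trans-hydrindanone + bromoform.
3. Hydrindanone ⇒ carvone: C1 is built by methylation, then allylation anti to the isopropenyl group. The cyclopentane ring is closed by metathesis of the allyl group (C2, C3) with the silyl enol ether of the C4 acetyl group. This closure is neutral, whereas an aldol closure through a C1-formyl ketone would risk deformylation and epimerisation at C5. Then i-Pr is added to C4 and oxygen to C6, both from the α face.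
4. After the enlargement: bromine is removed first, so that C10=O has one large flank (C1) and one small flank (C9–H) for a catalyst-controlled reduction to the 10α-alcohol. Then acetate, desilylation, and anisoate on the secondary 6-OH.
5. Ring order: six-membered (carvone) → five-membered (step 6) → three-membered and, by its opening, seven-membered (both in step 12).

Key step: step 12

Remark: daucane numbering of the target is used for all bicyclic compounds (the hydrindanes simply lack C9), and primed numbers are carvone positions. β is the face of the C1 methyl group, α that of H-5. TES = triethylsilyl, TBS = tert-butyldimethylsilyl.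

**Step 1**
Reactants: 1 (R)-(−)-carvone; 2 iodomethane
Product: 4 (5R,6S)-6-methylcarvone, via lithium dienolate 3 (not isolated)
Conditions: LDA, THF, −78 °C; MeI, −78 → 0 °C
Reagents that add atoms: iodomethane (2), CI
Why: Kinetic deprotonation of the cross-conjugated enone at C6′ (the only α′ position) and SN2 methylation of the dienolate (enolate alkylation) bring in the future C1 methyl group; the new centre needs no control because step 2 flattens it again.

**Step 2**
Reactants: 4 (5R,6S)-6-methylcarvone; 5 allyl bromide
Product: 7 (5S,6S)-6-allyl-6-methylcarvone, via lithium enolate 6 (not isolated)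
Conditions: LDA, THF, −78 → 0 °C; allyl bromide, DMPU, −78 °C → rt
Reagents that add atoms: allyl bromide (5), C=CCBr
Why: In this second enolate alkylation the tetrasubstituted enolate is attacked by allyl bromide on the face anti to the adjacent isopropenyl group, so the allyl chain (C2, C3) ends trans and the methyl group cis to C4, which sets quaternary C1 (S) and programmes the trans ring fusion.

**Step 3**
Reactants: 7 (5S,6S)-6-allyl-6-methylcarvone
Product: 8 side-chain epoxide of 7 (2-methyloxiran-2-yl at C5′; both oxirane epimers)
Conditions: mCPBA (1.0 equiv), NaHCO3, CH2Cl2, 0 °C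
Reagents that add atoms: mCPBA, OOC(=O)c1cccc(Cl)c1
Why: Prilezhaev epoxidation follows alkene nucleophilicity, so the 1,1-disubstituted isopropenyl group should react ahead of the monosubstituted allyl group and the electron-poor enone; the oxirane carbon is not controlled since it becomes the C4 carbonyl in step 4.

**Step 4**
Reactants: 8 side-chain epoxide of 7
Product: 9 (5R,6S)-5-acetyl-6-allyl-2,6-dimethylcyclohex-2-en-1-one (acetyl trans to allyl)
Conditions: H5IO6, THF–H2O, 0 °C → rt
Reagents that add atoms: water, O
Why: Periodic acid opens the epoxide to the glycol and cleaves it at once (Malaprade cleavage), which turns the isopropenyl carbon into the C4 ketone with its methyl group as C3 and spares the allyl group that ozone would also attack; C5 is safe because the equatorial acetyl group trans to the allyl chain is also the more stable arrangement.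

**Step 5**
Reactants: 9 (5R,6S)-5-acetyl-6-allyl-2,6-dimethylcyclohex-2-en-1-one
Product: 11 terminal TES enol ether of 9 (5′-[1-(triethylsilyloxy)ethenyl]), via lithium enolate 10 (not isolated)
Conditions: Et3SiCl, then LDA (1.05 equiv), THF, −78 °C
Reagents that add atoms: chlorotriethylsilane, CC[Si](Cl)(CC)CC
Why: Kinetic enolisation with LDA in the presence of the chlorosilane (internal quench) removes a proton from the acetyl methyl group rather than the hindered C5–H, and immediate O-silylation gives the terminal silyl enol ether before the enolate can equilibrate or add to C10.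

**Step 6**
Reactants: 11 terminal TES enol ether of 9
Product: 13 trans-hydrindenedione (3aS,7aR)-3a,5-dimethyl-2,3,7,7a-tetrahydro-1H-indene-1,4(3aH)-dione (C4 and C10 ketones; Δ7; 1β-Me; 5α-H), via cyclic silyl enol ether 12 (not isolated)
Conditions: Grubbs II (5 mol %), toluene (0.005 M), 70 °C; then 1 M HCl, THF, 0 °C
Reagents that add atoms: none
Why: Ring-closing metathesis of a terminal alkene with a silyl enol ether, a known entry to five-membered cyclic silyl enol ethers, joins C3 to C4 from the trans-diequatorial side chains under neutral conditions, and the cold acid then protonates C3 only, so that H-5 next to the new ketone is never enolised and the less stable trans fusion laid down in step 2 is kept.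

**Step 7**
Reactants: 13 trans-hydrindenedione; 14 isopropylmagnesium chloride
Product: 15 4β-hydroxy-4α-isopropyl-1β,8-dimethyl-5αH-hydrind-7-en-10-one
Conditions: i-PrMgCl, CeCl3, THF, −78 → −30 °C; aq. NH4Cl
Reagents that add atoms: isopropylmagnesium chloride (14), CC(C)[Mg]Cl
Why: The weakly basic organocerium reagent adds 1,2 to the cyclopentanone instead of enolising or reducing it, approaches C4 from the α face because the angular C1 methyl group stands 1,3-syn over the β face, and so gives the 4β-alcohol with the α-isopropyl group (4R), while the C10 carbonyl, conjugated and wedged between quaternary C1 and the C8 methyl group, should stay untouched.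

**Step 8**
Reactants: 15 4β-hydroxy-4α-isopropyl-1β,8-dimethyl-5αH-hydrind-7-en-10-one
Product: 16 4β,10-bis(triethylsilyloxy)-4α-isopropyl-1β,8-dimethyl-5αH-hydrinda-6,8(10)-diene
Conditions: Et3SiOTf, Et3N, CH2Cl2, 0 °C → rt
Reagents that add atoms: triethylsilyl triflate, CC[Si](CC)(CC)OS(=O)(=O)C(F)(F)F
Why: Soft enolisation with silyl triflate and amine can only take the γ-proton at C6, since C1 carries no hydrogen, and gives the linear C10=C8–C7=C6 dienol silyl ether, while the same reagent silylates the tertiary C4 hydroxyl group.

**Step 9**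
Reactants: 16 4β,10-bis(triethylsilyloxy) dienol ether
Product: 18 6α-hydroxy-4β-(triethylsilyloxy)-4α-isopropyl-1β,8-dimethyl-5αH-hydrind-7-en-10-one, via 6α,7α-epoxide 17 (not isolated)
Conditions: mCPBA, NaHCO3, CH2Cl2, −20 °C; aq. NaHCO3/Na2S2O3
Reagents that add atoms: mCPBA, OOC(=O)c1cccc(Cl)c1
Why: In this vinylogous Rubottom oxidation the peracid epoxidises the open, disubstituted C6=C7 end of the 1-silyloxydiene rather than the tetrasubstituted C8=C10 bond beside quaternary C1, the silyloxy group pushes the epoxide open to the γ-hydroxy enone (as in the 6-hydroxylation of steroidal 3,5-dienol ethers), and attack from the α face, the β face over C6 being covered by the C1 methyl group and the axial 4β-silyloxy group, sets the 6α (6S) alcohol.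

**Step 10**
Reactants: 18 6α-hydroxy enone
Product: 19 6α-(tert-butyldimethylsilyloxy)-4β-(triethylsilyloxy)-4α-isopropyl-1β,8-dimethyl-5αH-hydrind-7-en-10-one
Conditions: TBSOTf, 2,6-lutidine, CH2Cl2, −78 → 0 °C
Reagents that add atoms: tert-butyldimethylsilyl triflate, CC(C)(C)[Si](C)(C)OS(=O)(=O)C(F)(F)F
Why: Silyl triflate with a hindered pyridine base silylates the crowded secondary allylic alcohol without enolising the γ-oxygenated enone, and the TBS ether will outlast tert-butoxide, palladium hydride and borane.

**Step 11**
Reactants: 19 6α-TBS ether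
Product: 20 6α-(tert-butyldimethylsilyloxy)-4β,10-bis(triethylsilyloxy)-4α-isopropyl-1β,8-dimethyl-5αH-hydrind-8(10)-ene (C8=C10 silyl enol ether)
Conditions: Et3SiH, RhCl(PPh3)3 (3 mol %), THF, 50 °C
Reagents that add atoms: triethylsilane, CC[SiH](CC)CC
Why: Rhodium-catalysed 1,4-hydrosilylation of the enone with a monohydrosilane places hydrogen on C7 and silicon on oxygen and thus gives the tetrasubstituted C8=C10 silyl enol ether as a single regioisomer without forming a stereocentre; a dissolving-metal reduction is avoided because it would expel the C6 silyloxy group.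

**Step 12**
Reactants: 20 C8=C10 silyl enol ether; 21 bromoform
Product: 23 9-bromo-6α-(tert-butyldimethylsilyloxy)-4β-(triethylsilyloxy)dauc-8-en-10-one, via dibromocyclopropane 22 (not isolated)
Conditions: CHBr3, KOt-Bu, pentane, −40 → −10 °C; cold filtration; 2,6-lutidine, toluene, 100 °C
Reagents that add atoms: bromoform (21), BrC(Br)Br
Why: tert-Butoxide deprotonates bromoform, α-elimination gives singlet dibromocarbene, and this electrophile adds in one concerted [2+1] (cheletropic) step to the only C=C bond of 20, the electron-rich C8=C10 enol ether, which forms C8–C9 and C9–C10 and closes the three-membered ring of 22. On heating, the bromide that lies endo (over the six-membered ring) ionises while the shared C8–C10 bond opens in a disrotatory two-electron electrocyclic process, pushed by the silyloxy oxygen and the C8 methyl group, and bromide then takes the silyl group from the oxocarbenium ion; the seven-membered ring is thus closed by enlargement of the six-membered ring, not by an end-to-end cyclisation. The closest known reaction type is the addition of dihalocarbenes to cyclic silyl enol ethers with opening to the ring-enlarged 2-halo-enones. The only new stereocentres, C8 and C10 of 22, are set by approach of the carbene from the α face, away from the C1 methyl group, and vanish again in 23, so either facial course would end in the same product, while C1, C4, C5 and C6 are spectators. The step needs the carbon to enter between C10 and C8 and the new alkene to be cis: the first is secured by quaternary C1, which allows no other enol ether, and by the regiospecific origin of 20 in step 11, the second by the Woodward–Hoffmann–DePuy rule, since loss of the exo bromide would demand a trans double bond in a seven-membered ring. Triethylsilyl groups on O10 and O4 are chosen because they resist tert-butoxide better than trimethylsilyl groups, the base is filtered off cold so that the enone never meets it (it could expel the C6 silyloxy group through the C7 dienolate), and lutidine takes up acid formed from bromotriethylsilane.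

**Step 13**
Reactants: 23 9-bromo enone
Product: 24 6α-(tert-butyldimethylsilyloxy)-4β-(triethylsilyloxy)dauc-8-en-10-one
Conditions: Bu3SnH, Pd(PPh3)4 (5 mol %), THF, rt
Reagents that add atoms: none
Why: Palladium-catalysed hydrodebromination (oxidative addition into the activated C9–Br bond, hydride transfer from tin, reductive elimination) replaces bromine by hydrogen with the ring alkene in place, the β,β-disubstituted enone being a poor substrate for conjugate reduction; it comes before the reduction because a bromine at C9 would make both flanks of the C10 carbonyl large.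

**Step 14**
Reactants: 24 dauc-8-en-10-one
Product: 25 6α-(tert-butyldimethylsilyloxy)-4β-(triethylsilyloxy)dauc-8-en-10α-ol (10R)
Conditions: (S)-Me-CBS (0.3 equiv), BH3·SMe2, THF, −30 → 0 °C; MeOH
Reagents that add atoms: none
Why: Corey–Bakshi–Shibata reduction: the catalyst boron should bind the carbonyl lone pair on the side of the small C9–H flank, away from fully substituted C1, and the (S)-oxazaborolidine then passes hydride to the β face of C10, on a path staggered between the C1 methyl group and C2 and anti to C1–C5, to give the 10α (10R) allylic alcohol, with 1,2-selectivity ensured by the disubstituted β-carbon C8.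

**Step 15**
Reactants: 25 10α-alcohol; 26 acetic anhydride
Product: 27 10α-acetoxy-6α-(tert-butyldimethylsilyloxy)-4β-(triethylsilyloxy)dauc-8-ene
Conditions: Ac2O, DMAP, Et3N, CH2Cl2, rt
Reagents that add atoms: acetic anhydride (26), CC(=O)OC(C)=O
Why: DMAP-catalysed acylation of the only free hydroxyl group gives the 10α-acetate with retention, since the C10–O bond is not touched.

**Step 16**
Reactants: 27 10α-acetate
Product: 28 10α-acetoxydauc-8-ene-4β,6α-diol
Conditions: HF·pyridine, pyridine, THF, 0 °C → rt
Reagents that add atoms: none
Why: Fluoride-driven Si–O cleavage with pyridine-buffered HF removes both silyl groups under slightly acidic conditions, which avoid the acetate hydrolysis or migration that basic fluoride sources can cause and do not ionise the allylic acetate or the tertiary alcohol.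

**Step 17**
Reactants: 28 10α-acetoxydauc-8-ene-4β,6α-diol; 29 4-methoxybenzoyl chloride
Product: 30 10α-acetoxy-6α-(4-methoxybenzoyloxy)dauc-8-en-4β-ol (1S,4R,5S,6S,10R; CNP0256979.2)
Conditions: 4-MeOC6H4COCl, DMAP, pyridine, CH2Cl2, rt → 40 °C
Reagents that add atoms: 4-methoxybenzoyl chloride (29), COc1ccc(cc1)C(Cl)=O
Why: DMAP-catalysed acylation distinguishes the secondary 6α-hydroxyl group from the tertiary C4 hydroxyl group, which is buried between the isopropyl group and the ring fusion, and so gives the 6-anisoate, the target, without a protecting group on O4.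

**Compound list**
1 | (R)-(−)-carvone, (5R)-2-methyl-5-(prop-1-en-2-yl)cyclohex-2-en-1-one | CC1=CC[C@@H](C(C)=C)CC1=O | starting material
2 | iodomethane | CI | starting material
3 | cross-conjugated lithium dienolate of carvone | CC1=CC[C@@H](C(C)=C)C=C1O[Li] | intermediate
4 | (5R,6S)-6-methylcarvone (methyl trans to isopropenyl; any 6-epimer is carried along) | CC1=CC[C@@H](C(C)=C)[C@H](C)C1=O | intermediate
5 | allyl bromide | C=CCBr | starting material
6 | tetrasubstituted lithium enolate of 4 | CC1=CC[C@@H](C(C)=C)C(C)=C1O[Li] | intermediate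
7 | (5S,6S)-6-allyl-6-methylcarvone (allyl trans, methyl cis to isopropenyl) | CC1=CC[C@@H](C(C)=C)[C@](C)(CC=C)C1=O | intermediate
8 | side-chain epoxide of 7 (both oxirane epimers) | CC1=CC[C@@H](C2(C)CO2)[C@](C)(CC=C)C1=O | intermediate
9 | (5R,6S)-5-acetyl-6-allyl-2,6-dimethylcyclohex-2-en-1-one | CC1=CC[C@@H](C(C)=O)[C@](C)(CC=C)C1=O | intermediate
10 | terminal lithium enolate of the acetyl group of 9 | CC1=CC[C@@H](C(=C)O[Li])[C@](C)(CC=C)C1=O | intermediate
11 | terminal TES enol ether of 9 | CC1=CC[C@@H](C(=C)O[Si](CC)(CC)CC)[C@](C)(CC=C)C1=O | intermediate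
12 | cyclic TES enol ether, 4-(triethylsilyloxy)-1β,8-dimethyl-5αH-hydrinda-3,7-dien-10-one | CC1=CC[C@H]2C(O[Si](CC)(CC)CC)=CC[C@]2(C)C1=O | intermediate
13 | trans-hydrindenedione, (3aS,7aR)-3a,5-dimethyl-2,3,7,7a-tetrahydro-1H-indene-1,4(3aH)-dione | CC1=CC[C@H]2C(=O)CC[C@]2(C)C1=O | intermediate
14 | isopropylmagnesium chloride | CC(C)[Mg]Cl | starting material
15 | 4β-hydroxy-4α-isopropyl-1β,8-dimethyl-5αH-hydrind-7-en-10-one | CC1=CC[C@H]2[C@](O)(C(C)C)CC[C@]2(C)C1=O | intermediate
16 | 4β,10-bis(triethylsilyloxy)-4α-isopropyl-1β,8-dimethyl-5αH-hydrinda-6,8(10)-diene | CC1=C(O[Si](CC)(CC)CC)[C@@]2(C)CC[C@@](O[Si](CC)(CC)CC)(C(C)C)[C@@H]2C=C1 | intermediate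
17 | 6α,7α-epoxide of 16 | CC1=C(O[Si](CC)(CC)CC)[C@@]2(C)CC[C@@](O[Si](CC)(CC)CC)(C(C)C)[C@@H]2[C@H]3O[C@@H]13 | intermediate
18 | 6α-hydroxy-4β-(triethylsilyloxy)-4α-isopropyl-1β,8-dimethyl-5αH-hydrind-7-en-10-one | CC1=C[C@H](O)[C@H]2[C@](O[Si](CC)(CC)CC)(C(C)C)CC[C@]2(C)C1=O | intermediate
19 | 6α-TBS ether of 18 | CC1=C[C@H](O[Si](C)(C)C(C)(C)C)[C@H]2[C@](O[Si](CC)(CC)CC)(C(C)C)CC[C@]2(C)C1=O | intermediate
20 | C8=C10 TES enol ether of the trans-hydrindanone (4β-OTES, 6α-OTBS) | CC1=C(O[Si](CC)(CC)CC)[C@@]2(C)CC[C@@](O[Si](CC)(CC)CC)(C(C)C)[C@@H]2[C@@H](O[Si](C)(C)C(C)(C)C)C1 | intermediate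
21 | bromoform | BrC(Br)Br | starting material
22 | 9,9-dibromo-8α,10α-methano adduct of 20 (1-silyloxy-7,7-dibromobicyclo[4.1.0]heptane unit, CBr2 on the α face) | C[C@@]1(C2(Br)Br)C[C@H](O[Si](C)(C)C(C)(C)C)[C@H]3[C@](O[Si](CC)(CC)CC)(C(C)C)CC[C@]3(C)[C@@]12O[Si](CC)(CC)CC | intermediate
23 | 9-bromo-6α-(tert-butyldimethylsilyloxy)-4β-(triethylsilyloxy)dauc-8-en-10-one | CC1=C(Br)C(=O)[C@@]2(C)CC[C@@](O[Si](CC)(CC)CC)(C(C)C)[C@@H]2[C@@H](O[Si](C)(C)C(C)(C)C)C1 | intermediate
24 | 6α-(tert-butyldimethylsilyloxy)-4β-(triethylsilyloxy)dauc-8-en-10-one | CC1=CC(=O)[C@@]2(C)CC[C@@](O[Si](CC)(CC)CC)(C(C)C)[C@@H]2[C@@H](O[Si](C)(C)C(C)(C)C)C1 | intermediate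
25 | 6α-(tert-butyldimethylsilyloxy)-4β-(triethylsilyloxy)dauc-8-en-10α-ol | CC1=C[C@@H](O)[C@@]2(C)CC[C@@](O[Si](CC)(CC)CC)(C(C)C)[C@@H]2[C@@H](O[Si](C)(C)C(C)(C)C)C1 | intermediate
26 | acetic anhydride | CC(=O)OC(C)=O | starting material
27 | 10α-acetoxy-6α-(tert-butyldimethylsilyloxy)-4β-(triethylsilyloxy)dauc-8-ene | CC1=C[C@@H](OC(C)=O)[C@@]2(C)CC[C@@](O[Si](CC)(CC)CC)(C(C)C)[C@@H]2[C@@H](O[Si](C)(C)C(C)(C)C)C1 | intermediate
28 | 10α-acetoxydauc-8-ene-4β,6α-diol | CC1=C[C@@H](OC(C)=O)[C@@]2(C)CC[C@@](O)(C(C)C)[C@@H]2[C@@H](O)C1 | intermediate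
29 | 4-methoxybenzoyl chloride | COc1ccc(cc1)C(Cl)=O | starting material
30 | 10α-acetoxy-6α-(4-methoxybenzoyloxy)dauc-8-en-4β-ol (1S,4R,5S,6S,10R) | COc1ccc(C(=O)O[C@H]2CC(C)=C[C@@H](OC(C)=O)[C@@]3(C)CC[C@@](O)(C(C)C)[C@H]23)cc1 | target

**Total step count:** 17. **Longest linear sequence:** 17 steps, from 1 to 30.

**Steps most likely to fail**

**Step 12.** Carbene transfer to the tetrasubstituted enol ether beside quaternary C1 may be too slow. Cleavage of the enol ether by tert-butoxide, or premature opening while base is still present, could then take over.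
- The fallback sets out from 20. The smaller, neutral zinc carbenoid (Et2Zn, CH2I2, CH2Cl2, 0 °C; Simmons–Smith cyclopropanation) should give the 8α,10α-methano silyloxycyclopropane F1.
- FeCl3 in DMF oxidises it by one electron. The shared C8–C10 bond breaks towards the tertiary C8 radical, and chlorine transfer gives the ring-enlarged 8-chloro-8-methyl ketone F2 (both C8 epimers).
- NaOAc in warm methanol then removes HCl towards C9.
- The fallback comes back to the route at enone 24 and makes step 13 superfluous.

**Step 14.** Facial selectivity may be poor if catalyst control and the intrinsic preference of the ketone for hydride approach anti to the C1 methyl group oppose each other.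
- The fallback sets out from 24. A Luche reduction (NaBH4, CeCl3, MeOH, −40 °C) follows the intrinsic bias and should give the 10β-alcohol F3.
- A Mitsunobu reaction with 4-nitrobenzoic acid (PPh3, DIAD, toluene) inverts C10 by carboxylate attack from the α face. This kind of inversion is known for neopentylic 17β-hydroxy steroids, and it gives the 10α-(4-nitrobenzoate) F4.
- K2CO3 in methanol frees the alcohol, and the fallback comes back to the route at 25.

**Step 9.** The peracid may attack the C8=C10 enol ether bond instead (α-hydroxylation at C8), or approach from the β face.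
- The fallback sets out from 16. Singlet oxygen (O2, tetraphenylporphyrin, hν, CH2Cl2, −78 °C) adds [4+2] to the diene termini C6 and C10 from the α face. This mode of addition fixes the γ-regiochemistry and gives the 6α,10α-endoperoxide F5.
- Thiourea in methanol reduces the O–O bond, and the C10 silyl hemiketal collapses to the enone.
- The fallback comes back to the route at 18.

**Further compounds**
F1 | step 12 | 8α,10α-methano silyloxycyclopropane from 20 (CH2 in place of CBr2) | C[C@@]1(C2)C[C@H](O[Si](C)(C)C(C)(C)C)[C@H]3[C@](O[Si](CC)(CC)CC)(C(C)C)CC[C@]3(C)[C@@]12O[Si](CC)(CC)CC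
F2 | step 12 | 8-chloro-6α-(tert-butyldimethylsilyloxy)-4β-(triethylsilyloxy)daucan-10-one (both C8 epimers) | CC1(Cl)CC(=O)[C@@]2(C)CC[C@@](O[Si](CC)(CC)CC)(C(C)C)[C@@H]2[C@@H](O[Si](C)(C)C(C)(C)C)C1
F3 | step 14 | 6α-(tert-butyldimethylsilyloxy)-4β-(triethylsilyloxy)dauc-8-en-10β-ol | CC1=C[C@H](O)[C@@]2(C)CC[C@@](O[Si](CC)(CC)CC)(C(C)C)[C@@H]2[C@@H](O[Si](C)(C)C(C)(C)C)C1
F4 | step 14 | 10α-(4-nitrobenzoyloxy)-6α-(tert-butyldimethylsilyloxy)-4β-(triethylsilyloxy)dauc-8-ene | CC1=C[C@@H](OC(=O)c3ccc(cc3)[N+](=O)[O-])[C@@]2(C)CC[C@@](O[Si](CC)(CC)CC)(C(C)C)[C@@H]2[C@@H](O[Si](C)(C)C(C)(C)C)C1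
F5 | step 9 | 6α,10α-endoperoxide of 16 | CC1=C[C@@H]2OO[C@@]1(O[Si](CC)(CC)CC)[C@@]3(C)CC[C@@](O[Si](CC)(CC)CC)(C(C)C)[C@H]23
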